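**Retrosynthetic overview**
1. Paxidal ⇐ 11,12-diol 16 (double Swern) ⇐ 11-alcohol 15 (C12–O by allylic C–H oxidation) ⇐ dienyl acetate 13 (9α-H by kinetic protonation and in-situ reduction).
2. Key disconnection, the C1–O–acyl ester bond: 13 ⇐ C1 ketone 11 + cinnamaldehyde 12, by a redox-neutral reductive cinnamoylation that also sets C1.
3. 11 ⇐ trans-1,4-dione 10 (C4-selective methylenation; C3 and C5 by equilibration) ⇐ cis adduct 7.
4. 7 ⇐ quinone monoketal 3 + acetoxy-vinylallene 6 by enantioselective Diels–Alder; the ketal C–O bonds switch off the C4 carbonyl and so fix the regiochemistry.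
5. Ring order: ring A is the carbocycle of 2,5-dimethylphenol (dearomatised by C–O bond formation); ring B is then closed onto it by the cycloaddition.

Convention (one line): bicyclic compounds carry drimane-type locants (ring A = C1–C5, C10; ring B = C5–C10; C11 on C9; C12 on C8; C13 = exocyclic carbon on C4; C14 = methyl on C3; C15 = methyl on C10), β is the face of C15, and BINOL in step 4 is used as the enantiomer that delivers the drawn configuration.

**Route**

Step 1
Reactants: 1 2,5-dimethylphenol
Product: 3 4,4-dimethoxy-2,5-dimethylcyclohexa-2,5-dien-1-one, via 4-methoxy-2,5-dimethylphenol 2 (not isolated)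
Conditions: PhI(OAc)2 (2.2 equiv), MeOH, 0 → 23 °C
Reagents that add atoms: methanol CO
Why: Hypervalent-iodine oxidative dearomatisation of a para-unsubstituted phenol in methanol forms two C–O bonds at the para carbon (first the p-methoxyphenol, then the quinone monoketal), masking the future C4 carbonyl so that C1=O alone polarises the dienophile; no stereocentre is created.

Step 2
Reactants: 4 3-methylpent-1-en-4-yn-3-ol (racemic)
Product: 5 3-methylpent-1-en-4-yn-3-yl acetate
Conditions: Ac2O, Et3N, DMAP (10 mol %), CH2Cl2, 23 °C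
Reagents that add atoms: acetic anhydride CC(=O)OC(C)=O
Why: DMAP-catalysed O-acylation (nucleophilic catalysis) of the tertiary propargylic alcohol; its racemic stereocentre is lost in the next step.

Step 3
Reactants: 5 3-methylpent-1-en-4-yn-3-yl acetate
Product: 6 3-methylpenta-1,2,4-trien-1-yl acetate (racemic allene)
Conditions: AgBF4 (2 mol %), CH2Cl2, 0 → 23 °C, used at once
Reagents that add atoms: none
Why: AgBF4-catalysed [3,3]-sigmatropic 1,3-acyloxy shift of a tertiary propargylic ester (Saucy–Marbet-type rearrangement) gives the conjugated acetoxy-vinylallene; its axial chirality is racemic, which does not matter because C9 and C11 stay sp2 in the adduct.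

Step 4
Reactants: 3 4,4-dimethoxy-2,5-dimethylcyclohexa-2,5-dien-1-one, 6 3-methylpenta-1,2,4-trien-1-yl acetate
Product: 7 cis-fused ketal enone adduct (C1=O; C2=C3; 4,4-(OCH3)2; C7=C8; C9=C11H–OAc E; 5β-H; 10β-CH3)
Conditions: TiCl2(O-i-Pr)2 (10 mol %), BINOL (10 mol %, antipode giving 7), 4 Å MS, 6 (2.5 equiv), CH2Cl2, −30 → 0 °C
Reagents that add atoms: none
Why: Enantioselective Lewis-acid-catalysed Diels–Alder reaction (binaphthol–titanium catalysis of quinone monoketals): with C1=O as the only activating group the nucleophilic vinyl terminus C6 bonds to the β-carbon C5 and the allene sp-carbon C9 to the α-carbon C10 of the less hindered α-methyl alkene, suprafacial addition gives the cis ring fusion, the catalyst selects the enantiotopic face and so fixes quaternary C10, and because C9 remains sp2 no endo/exo question arises there (any Z enol acetate converges in step 8).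

Step 5
Reactants: 7 cis-fused ketal enone adduct
Product: 10 trans-fused 1,4-dione (3β-CH3; 5α-H; 10β-CH3), via cis-enedione 8 (not isolated), via cis-dione 9 (not isolated)
Conditions: AcOH/H2O (4:1), 40 °C; then Zn dust, 23 °C; then DBU (0.2 equiv), PhMe, 40 °C
Reagents that add atoms: water O
Why: Ketal hydrolysis unveils the C4 ketone, Zn/AcOH reduces the C2=C3 bond of the ene-1,4-dione, and base equilibration through the C4 enols gives the thermodynamic trans-fused diketone with 5α-H and equatorial 3β-methyl (the same preference as 5α-4-keto steroids), so C5 and C3 are set under thermodynamic control.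

Step 6
Reactants: 10 trans-fused 1,4-dione
Product: 11 4-methylene 1-ketone (C4=C13H2; C1=O; otherwise as 10)
Conditions: Zn, CH2Br2, TiCl4, THF/CH2Cl2, 0 → 23 °C
Reagents that add atoms: dibromomethane BrCBr
Why: Takai–Lombardo methylenation is non-basic (no epimerisation at C3 or C5), spares the enol acetate, and should take the C4 carbonyl in preference to the neopentyl C1 carbonyl, which is flanked by quaternary C10 and by the peri enol-acetate CH; no stereocentre is formed.

Step 7
Reactants: 11 4-methylene 1-ketone, 12 (E)-cinnamaldehyde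
Product: 13 1β-(E)-cinnamoyloxy dienyl acetate (1α-H; C4=C13H2; C9=C11H–OAc E)
Conditions: Al(O-i-Pr)3 (10 mol %), 12 (1.5 equiv, syringe pump, 12 h), PhMe, 50 °C
Reagents that add atoms: none
Why: Proposed new method: an aluminium-alkoxide-relayed crossed Tishchenko reaction (formal hydroacylation of the C1=O bond) in which the Al-bound C1 alkoxide adds to slowly dosed cinnamaldehyde and the resulting hemiacetalate passes its hydride through a six-membered Meerwein–Ponndorf–Verley-type transition state to the next ketone molecule (kept in large excess over free aldehyde), entering C1 from the α face anti to the axial C15 methyl so that the ester C–O bond and the 1β centre are set in one operation; the closest known reactions are the Tishchenko and Evans–Tishchenko reactions and ketone hydroacylation, so far limited to aldehydes, β-hydroxy ketones or activated or chelating ketones.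

Step 8
Reactants: 13 1β-(E)-cinnamoyloxy dienyl acetate
Product: 15 1β-cinnamoyloxy 11-alcohol (9β-CH2OH; 9α-H; C7=C8; 8-CH3), via 11-aldehyde 14 (not isolated)
Conditions: NaBH4, MeOH/THF (1:1), 0 °C; AcOH quench at 0 °C
Reagents that add atoms: none
Why: Borohydride/methoxide cleaves the dienol acetate, the dienolate is protonated kinetically at the α-carbon C9 from the α face (anti to C15 and the 1β-ester), and the β,γ-unsaturated aldehyde is reduced at once before it can conjugate or epimerise (the classical dienol acetate to homoallylic alcohol reduction), which sets 9α-H; the cold acidic quench forestalls a 1→11 acyl shift.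

Step 9
Reactants: 15 1β-cinnamoyloxy 11-alcohol
Product: 16 1β-cinnamoyloxy 11,12-diol
Conditions: SeO2 (0.3 equiv), t-BuOOH (3 equiv), CH2Cl2, 23 °C
Reagents that add atoms: tert-butyl hydroperoxide CC(C)(C)OO
Why: Selenium dioxide allylic oxidation (ene reaction then [2,3]-sigmatropic shift) forms the C12–O bond at the methyl on the more substituted end of the trisubstituted alkene, as for drimenol, while the exocyclic methylene has only tertiary allylic C–H and reacts more slowly; no stereocentre is touched.

Step 10
Reactants: 16 1β-cinnamoyloxy 11,12-diol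
Product: 17 Paxidal
Conditions: (COCl)2, DMSO, CH2Cl2, −78 °C; Et3N, −78 → −30 °C
Reagents that add atoms: none
Why: Swern oxidation of the 11,12-diol at low temperature gives the 7-ene-11,12-dial without epimerising the base-sensitive C9 centre (the established polygodial end game), and the cinnamate is untouched.

**Compound list**

1 | 2,5-dimethylphenol | Cc1ccc(C)c(O)c1 | starting material
2 | 4-methoxy-2,5-dimethylphenol | COc1cc(C)c(O)cc1C | intermediate
3 | 4,4-dimethoxy-2,5-dimethylcyclohexa-2,5-dien-1-one | O=C1C(C)=CC(OC)(OC)C(C)=C1 | intermediate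
4 | 3-methylpent-1-en-4-yn-3-ol (racemic) | C=CC(C)(O)C#C | starting material
5 | 3-methylpent-1-en-4-yn-3-yl acetate (racemic) | C=CC(C)(OC(C)=O)C#C | intermediate
6 | 3-methylpenta-1,2,4-trien-1-yl acetate (racemic allene) | CC(=O)OC=C=C(C)C=C | intermediate
7 | cis-fused Diels–Alder adduct: ring A C1=O, C2=C3 (3-CH3), C4(OCH3)2; ring B C7=C8 (8-CH3), C9=C11H–OAc (E); 10β-CH3, 5β-H | COC1(OC)C(C)=CC(=O)[C@]2(C)/C(=C/OC(C)=O)C(C)=CC[C@H]12 | intermediate
8 | cis-fused ene-1,4-dione: 7 with C4=O in place of the ketal | O=C1C(C)=CC(=O)[C@]2(C)/C(=C/OC(C)=O)C(C)=CC[C@H]12 | intermediate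
9 | cis-fused 1,4-dione: C1=O, C4=O, 3β-CH3, 5β-H, 10β-CH3 (5-epimer of 10, formed together with its 3-epimer) | O=C1[C@@H](C)CC(=O)[C@]2(C)/C(=C/OC(C)=O)C(C)=CC[C@H]12 | intermediate
10 | trans-fused 1,4-dione: C1=O, C4=O, 3β-CH3, 5α-H, 10β-CH3, C7=C8 (8-CH3), C9=C11H–OAc (E) | O=C1[C@@H](C)CC(=O)[C@]2(C)/C(=C/OC(C)=O)C(C)=CC[C@@H]12 | intermediate
11 | 4-methylene 1-ketone: 10 with C4=C13H2 in place of C4=O | C=C1[C@@H](C)CC(=O)[C@]2(C)/C(=C/OC(C)=O)C(C)=CC[C@@H]12 | intermediate
12 | (E)-cinnamaldehyde | O=C/C=C/c1ccccc1 | starting material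
13 | 1β-(E)-cinnamoyloxy dienyl acetate: 11 with C1=O converted into 1β-O-cinnamoyl, 1α-H | C=C1[C@@H](C)C[C@@H](OC(=O)/C=C/c2ccccc2)[C@]2(C)/C(=C/OC(C)=O)C(C)=CC[C@@H]12 | intermediate
14 | 11-aldehyde: 1β-cinnamoyloxy, 3β-CH3, 4(13)-methylene, 5α-H, C7=C8 (8-CH3), 9β-CHO (9α-H), 10β-CH3 | C=C1[C@@H](C)C[C@@H](OC(=O)/C=C/c2ccccc2)[C@]2(C)[C@@H](C=O)C(C)=CC[C@@H]12 | intermediate
15 | 11-alcohol: 14 with 9β-CH2OH | C=C1[C@@H](C)C[C@@H](OC(=O)/C=C/c2ccccc2)[C@]2(C)[C@@H](CO)C(C)=CC[C@@H]12 | intermediate
16 | 11,12-diol: 15 with 8-CH2OH | C=C1[C@@H](C)C[C@@H](OC(=O)/C=C/c2ccccc2)[C@]2(C)[C@@H](CO)C(CO)=CC[C@@H]12 | intermediate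
17 | Paxidal: 1β-(E)-cinnamoyloxy-3β-methyl-4(13)-methylene-5α-H-10β-methyl-7-ene-11,12-dial, 9α-H | C=C1[C@@H](C)C[C@@H](OC(=O)/C=C/c2ccccc2)[C@]2(C)[C@@H](C=O)C(C=O)=CC[C@@H]12 | target

**Step count and risks**

Total: 10 steps. Longest linear sequence: 9 steps (from 4 through 5, 6, 7, 10, 11, 13, 15, 16 to 17); 8 steps from 1.

Step 4 (Diels–Alder). Risk: a hindered α-methyl monoketal, a labile racemic allenyl acetate and an untested catalyst–substrate pair may give low rate or low enantioselectivity. Fallback (auxiliary control in place of catalyst control, known chemistry), setting out from 3: transketalisation with (2R,3R)-butane-2,3-diol (PPTS, PhH, 60 °C) gives the spiro-ketal dienone (2R,3R)-2,3,6,9-tetramethyl-1,4-dioxaspiro[4.5]deca-6,9-dien-8-one F1. A thermal, uncatalysed Diels–Alder reaction with 6 (PhMe, 90 °C), face-controlled by the dioxolane methyl groups, gives the cis-fused spiro-ketal adduct F2; the (2S,3S)-diol is used if the facial sense is opposite. Hydrolysis with 1 M HCl/THF releases the diol and gives enedione 8, which continues inside step 5, so the route is rejoined at 10.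

Step 6 (site-selective methylenation). Risk: the C1 ketone may compete with C4. Fallback (temporary protection instead of relying on steric bias), setting out from 10: kinetic deprotonation of the C1 ketone at the C2 methylene and O-silylation (LDA, THF, −78 °C; TBSOTf) gives the C1 silyl enol ether F3. Wittig methylenation of the one remaining ketone (Ph3P=CH2, THF, 0 → 23 °C) gives the 4-methylene silyl enol ether F4. HF·pyridine (THF, 0 °C) returns the route at 11.

Step 7 (the proposed new step). Risk: homo-Tishchenko dimerisation of cinnamaldehyde, slow hydride transfer to the hindered ketone, or alkoxide attack on the enol acetate. Fallback (two separate known steps instead of one redox-neutral coupling), setting out from 11: LiAlH(O-t-Bu)3 (THF, 0 °C), with hydride delivery from the α face, gives the 1β-alcohol F5. Acylation with (E)-cinnamoyl chloride (DMAP, pyridine, CH2Cl2, 23 °C) returns the route at 13.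

**Further compounds**

F1 | step 4 | (2R,3R)-2,3,6,9-tetramethyl-1,4-dioxaspiro[4.5]deca-6,9-dien-8-one | O=C1C(C)=CC2(O[C@H](C)[C@@H](C)O2)C(C)=C1
F2 | step 4 | cis-fused spiro-ketal adduct: 7 with the 4,4-dimethoxy group replaced by a spiro (4R,5R)-4,5-dimethyl-1,3-dioxolane | C[C@H]1OC2(O[C@@H]1C)C(C)=CC(=O)[C@]3(C)/C(=C/OC(C)=O)C(C)=CC[C@H]23
F3 | step 6 | C1 tert-butyldimethylsilyl enol ether of 10 (C1=C2 enol ether, C4=O) | O=C1[C@@H](C)C=C(O[Si](C)(C)C(C)(C)C)[C@]2(C)/C(=C/OC(C)=O)C(C)=CC[C@@H]12
F4 | step 6 | 4-methylene C1 silyl enol ether (F3 with C4=C13H2) | C=C1[C@@H](C)C=C(O[Si](C)(C)C(C)(C)C)[C@]2(C)/C(=C/OC(C)=O)C(C)=CC[C@@H]12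
F5 | step 7 | 1β-alcohol: 11 with C1=O reduced to 1β-OH (1α-H) | C=C1[C@@H](C)C[C@@H](O)[C@]2(C)/C(=C/OC(C)=O)C(C)=CC[C@@H]12
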